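## Retrosynthetic overview

1. Kanzonol S 18 ⇐ tris-silyl ether 17 by fluoride in the last step; the acetate, the E olefin and the 2S centre are all in place before it.
2. C8–CH2 (key): 17 ⇐ O5-allyl ether 14 by a Lewis-acid para-Claisen–Cope relay. The enabling feature is that on ring A C8 is para to the C5 oxygen, and that this oxygen is the peri one paired with the C4 carbonyl of ring C. It is therefore the only hydrogen-bonded phenol (selectively left free) and a bidentate site for Eu(fod)3, and both of its ortho carbons, C6 and C4a, can only pass the allyl unit on to C8.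
3. O5–CH2: 14 ⇐ (S)-flavanone 13 + (E)-allylic alcohol 5 (Mitsunobu); 5 ⇐ prenol 1 by E-selective SeO2 oxidation.
4. C2–aryl: 13 ⇐ 7-silyloxychromone 12 + arylboronic acid 10 (rhodium-catalysed asymmetric 1,4-addition sets 2S).
5. Ring order: rings A and C enter fused as commercial 5,7-dihydroxychromone 11, and ring B enters as 4-bromocatechol 6 and is attached at C2 in step 8. No ring is closed anywhere; ring A is only dearomatised twice and rearomatised in the key step.

Key step: step 10

Assumption: the (S)-bisphosphine in step 8 is taken to give the 2S flavanone by analogy with the (S)-3-aryl ketones it gives from cyclic enones; should the sense prove opposite, the (R)-ligand is used and nothing else changes.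

## Route

Step 1
Reactants: 1 3-methylbut-2-en-1-ol (prenol)
Product: 2 tert-butyldimethyl[(3-methylbut-2-en-1-yl)oxy]silane
Conditions: TBSCl, imidazole, CH2Cl2, 0 °C to rt
Reagents that add atoms: tert-butyldimethylsilyl chloride, CC(C)(C)[Si](C)(C)Cl
Why: Standard silylation of a primary alcohol masks the oxygen that must later be free for the etherification.

Step 2
Reactants: 2 tert-butyldimethyl[(3-methylbut-2-en-1-yl)oxy]silane
Product: 3 (E)-4-[(tert-butyldimethylsilyl)oxy]-2-methylbut-2-en-1-ol
Conditions: SeO2 (cat.), t-BuOOH, salicylic acid (cat.), CH2Cl2, 0 °C to rt; the minor over-oxidised enal is separated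
Reagents that add atoms: selenium dioxide, O=[Se]=O (catalytic oxygen carrier); tert-butyl hydroperoxide, CC(C)(C)OO (terminal oxidant)
Why: The Riley allylic oxidation (ene reaction, then [2,3]-sigmatropic shift) acts at the more substituted olefin terminus and should attack the methyl group trans to the CH2OSi chain, which sets the E geometry of the future side chain.

Step 3
Reactants: 3 (E)-4-[(tert-butyldimethylsilyl)oxy]-2-methylbut-2-en-1-ol
Product: 4 (E)-4-[(tert-butyldimethylsilyl)oxy]-2-methylbut-2-en-1-yl acetate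
Conditions: Ac2O, pyridine, DMAP (cat.), CH2Cl2, 0 °C to rt
Reagents that add atoms: acetic anhydride, CC(=O)OC(C)=O
Why: Routine DMAP-catalysed acetylation of a primary allylic alcohol installs the acetate of the target at the outset.

Step 4
Reactants: 4 (E)-4-[(tert-butyldimethylsilyl)oxy]-2-methylbut-2-en-1-yl acetate
Product: 5 (E)-4-hydroxy-2-methylbut-2-en-1-yl acetate
Conditions: HF·pyridine, pyridine, THF, 0 °C to rt
Reagents that add atoms: none
Why: Acidic fluoride cleaves the primary silyl ether without touching the acetate, and the trans arrangement of the two oxygens across the olefin rules out acetyl migration.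

Step 5
Reactants: 6 4-bromobenzene-1,2-diol (4-bromocatechol)
Product: 7 4-bromo-1,2-bis[(tert-butyldimethylsilyl)oxy]benzene
Conditions: TBSCl (2.2 equiv), imidazole, DMF, rt
Reagents that add atoms: tert-butyldimethylsilyl chloride, CC(C)(C)[Si](C)(C)Cl
Why: Standard bis-silylation of a catechol, chosen because aryl silyl ethers can be removed at the end by fluoride under non-basic conditions.

Step 6
Reactants: 7 4-bromo-1,2-bis[(tert-butyldimethylsilyl)oxy]benzene
Product: 10 [3,4-bis(tert-butyldimethylsilyloxy)phenyl]boronic acid, via aryllithium 8 (not isolated), via lithium aryltriisopropoxyborate 9 (not isolated)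
Conditions: n-BuLi, THF, −78 °C; B(OiPr)3, −78 °C to rt; dilute aq. HCl, 0 °C
Reagents that add atoms: triisopropyl borate, CC(C)OB(OC(C)C)OC(C)C; water, O; n-butyllithium, [Li]CCCC (lithium in 8 and 9 only)
Why: Bromine–lithium exchange, borylation and mild hydrolysis is the standard route to arylboronic acids, and because the lithium sits meta and para to the silyloxy groups no retro-Brook silyl shift is expected.

Step 7
Reactants: 11 5,7-dihydroxy-4H-chromen-4-one
Product: 12 7-[(tert-butyldimethylsilyl)oxy]-5-hydroxy-4H-chromen-4-one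
Conditions: TBSCl (1.05 equiv), imidazole, DMF, 0 °C
Reagents that add atoms: tert-butyldimethylsilyl chloride, CC(C)(C)[Si](C)(C)Cl
Why: The C7 hydroxyl is the more acidic, unhindered phenol whereas the C5 hydroxyl is locked in a hydrogen bond to the C4 carbonyl, so one equivalent of silyl chloride should react at O7 only.

Step 8
Reactants: 12 7-[(tert-butyldimethylsilyl)oxy]-5-hydroxy-4H-chromen-4-one; 10 [3,4-bis(tert-butyldimethylsilyloxy)phenyl]boronic acid
Product: 13 (2S)-2-{3,4-bis[(tert-butyldimethylsilyl)oxy]phenyl}-7-[(tert-butyldimethylsilyl)oxy]-5-hydroxy-2,3-dihydro-4H-chromen-4-one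
Conditions: [Rh(OH)(cod)]2 (cat.), (S)-2,2'-bis[bis(3,4,5-trifluorophenyl)phosphino]-6,6'-dimethoxy-1,1'-biphenyl (cat.), toluene/H2O, 30 °C, no added base
Reagents that add atoms: none
Why: In this Hayashi–Miyaura asymmetric 1,4-addition the aryl–rhodium complex of the (S)-bisphosphine should add to the face of C2=C3 that corresponds to 2S, while the electron-poor ligand and base-free medium favour protonation of the rhodium enolate over ring opening and spare the aryl silyl ethers.

Step 9
Reactants: 13 (2S)-flavanone with free C5 hydroxyl; 5 (E)-4-hydroxy-2-methylbut-2-en-1-yl acetate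
Product: 14 (2E)-4-{[(2S)-2-{3,4-bis[(tert-butyldimethylsilyl)oxy]phenyl}-7-[(tert-butyldimethylsilyl)oxy]-4-oxo-3,4-dihydro-2H-chromen-5-yl]oxy}-2-methylbut-2-en-1-yl acetate
Conditions: PPh3, DIAD, THF, 0 °C to rt
Reagents that add atoms: none
Why: The Mitsunobu reaction alkylates the only free phenol at oxygen under neutral conditions by SN2 attack at the primary allylic carbon, so neither the olefin geometry nor the base-sensitive C2 stereocentre is touched.

Step 10
Reactants: 14 (2S)-5-O-[(E)-4-acetoxy-3-methylbut-2-enyl] flavanone tris-silyl ether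
Product: 17 (2E)-4-[(2S)-2-{3,4-bis[(tert-butyldimethylsilyl)oxy]phenyl}-7-[(tert-butyldimethylsilyl)oxy]-5-hydroxy-4-oxo-3,4-dihydro-2H-chromen-8-yl]-2-methylbut-2-en-1-yl acetate, via C6 ortho-dienone 15 (not isolated), via C8 para-dienone 16 (not isolated)
Conditions: Eu(fod)3 (cat.; fod = 6,6,7,7,8,8,8-heptafluoro-2,2-dimethyloctane-3,5-dionate), ethanol-free CHCl3, 60–70 °C, sealed tube, argon
Reagents that add atoms: none
Why: Eu(fod)3 binds the O5/C4=O site and triggers an aromatic Claisen [3,3] shift of the allyl group from O5 to C6 (or C4a), giving dearomatised ortho-dienone 15 with the inverted, branched allyl unit; a Cope [3,3] shift then carries it to C8, forming the C8–CH2 bond with the linear connectivity restored, and tautomerisation of para-dienone 16 rearomatises ring A and frees the chelated C5 hydroxyl. The closest known reaction type is the Eu(fod)3-catalysed para-Claisen–Cope rearrangement of 5-O-prenyl flavanones and flavones to their 8-prenyl isomers. No ring is closed; ring A is only dearomatised and rearomatised. No new stereocentre is formed, but the E geometry of the side-chain olefin must survive: both shifts are suprafacial and should pass through chair transition states, which returns the original geometry after the double allylic inversion, whereas a Z olefin would need one chair and one boat. The step needs para over ortho selectivity, which is secured because C4a is blocked and can only relay to C8, and because dienone 15 carries a quaternary carbon squeezed between C5=O and the C7 silyloxy group, so the second shift should outrun enolisation. The C2 stereocentre is not at risk because the medium is neutral and the enolate needed to open ring C is never formed.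

Step 11
Reactants: 17 (2S)-8-[(E)-4-acetoxy-3-methylbut-2-enyl]-5-hydroxy flavanone tris-silyl ether
Product: 18 Kanzonol S, (2E)-4-[(2S)-2-(3,4-dihydroxyphenyl)-5,7-dihydroxy-4-oxo-3,4-dihydro-2H-chromen-8-yl]-2-methylbut-2-en-1-yl acetate
Conditions: HF·pyridine, pyridine, THF, 0 °C to rt
Reagents that add atoms: none
Why: Buffered HF·pyridine should cleave the three aryl silyl ethers under weakly acidic conditions that spare the allylic acetate and avoid the base-induced opening of ring C, so the 2S centre and the E olefin are carried into the target.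

## Compound list

1 | 3-methylbut-2-en-1-ol (prenol) | CC(C)=CCO | starting material
2 | tert-butyldimethyl[(3-methylbut-2-en-1-yl)oxy]silane | CC(C)=CCO[Si](C)(C)C(C)(C)C | intermediate
3 | (E)-4-[(tert-butyldimethylsilyl)oxy]-2-methylbut-2-en-1-ol | OC/C(C)=C/CO[Si](C)(C)C(C)(C)C | intermediate
4 | (E)-4-[(tert-butyldimethylsilyl)oxy]-2-methylbut-2-en-1-yl acetate | CC(=O)OC/C(C)=C/CO[Si](C)(C)C(C)(C)C | intermediate
5 | (E)-4-hydroxy-2-methylbut-2-en-1-yl acetate | CC(=O)OC/C(C)=C/CO | intermediate
6 | 4-bromobenzene-1,2-diol | Oc1ccc(Br)cc1O | starting material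
7 | 4-bromo-1,2-bis[(tert-butyldimethylsilyl)oxy]benzene | CC(C)(C)[Si](C)(C)Oc1ccc(Br)cc1O[Si](C)(C)C(C)(C)C | intermediate
8 | [3,4-bis(tert-butyldimethylsilyloxy)phenyl]lithium | [Li]c1ccc(O[Si](C)(C)C(C)(C)C)c(O[Si](C)(C)C(C)(C)C)c1 | intermediate
9 | lithium [3,4-bis(tert-butyldimethylsilyloxy)phenyl]tri(propan-2-yloxy)borate | [Li+].CC(C)O[B-](OC(C)C)(OC(C)C)c1ccc(O[Si](C)(C)C(C)(C)C)c(O[Si](C)(C)C(C)(C)C)c1 | intermediate
10 | [3,4-bis(tert-butyldimethylsilyloxy)phenyl]boronic acid | OB(O)c1ccc(O[Si](C)(C)C(C)(C)C)c(O[Si](C)(C)C(C)(C)C)c1 | intermediate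
11 | 5,7-dihydroxy-4H-chromen-4-one | O=c1ccoc2cc(O)cc(O)c12 | starting material
12 | 7-[(tert-butyldimethylsilyl)oxy]-5-hydroxy-4H-chromen-4-one | O=c1ccoc2cc(O[Si](C)(C)C(C)(C)C)cc(O)c12 | intermediate
13 | (2S)-2-{3,4-bis[(tert-butyldimethylsilyl)oxy]phenyl}-7-[(tert-butyldimethylsilyl)oxy]-5-hydroxy-2,3-dihydro-4H-chromen-4-one | c1c(O[Si](C)(C)C(C)(C)C)cc(O)c2c1O[C@H](c1ccc(O[Si](C)(C)C(C)(C)C)c(O[Si](C)(C)C(C)(C)C)c1)CC2=O | intermediate
14 | (2E)-4-{[(2S)-2-{3,4-bis[(tert-butyldimethylsilyl)oxy]phenyl}-7-[(tert-butyldimethylsilyl)oxy]-4-oxo-3,4-dihydro-2H-chromen-5-yl]oxy}-2-methylbut-2-en-1-yl acetate | CC(=O)OC/C(C)=C/COc1cc(O[Si](C)(C)C(C)(C)C)cc2c1C(=O)C[C@@H](c1ccc(O[Si](C)(C)C(C)(C)C)c(O[Si](C)(C)C(C)(C)C)c1)O2 | intermediate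
15 | C6 ortho-dienone: 2-[(2S)-2-{3,4-bis[(tert-butyldimethylsilyl)oxy]phenyl}-7-[(tert-butyldimethylsilyl)oxy]-4,5-dioxo-3,4,5,6-tetrahydro-2H-chromen-6-yl]-2-methylbut-3-en-1-yl acetate (transient centres at C6 and the side-chain quaternary carbon not specified) | CC(=O)OCC(C)(C=C)C1C(=O)C2=C(O[C@H](c3ccc(O[Si](C)(C)C(C)(C)C)c(O[Si](C)(C)C(C)(C)C)c3)CC2=O)C=C1O[Si](C)(C)C(C)(C)C | intermediate
16 | C8 para-dienone: (2E)-4-[(2S)-2-{3,4-bis[(tert-butyldimethylsilyl)oxy]phenyl}-7-[(tert-butyldimethylsilyl)oxy]-4,5-dioxo-3,4,5,8-tetrahydro-2H-chromen-8-yl]-2-methylbut-2-en-1-yl acetate (transient centre at C8 not specified) | CC(=O)OC/C(C)=C/CC1C(O[Si](C)(C)C(C)(C)C)=CC(=O)C2=C1O[C@H](c1ccc(O[Si](C)(C)C(C)(C)C)c(O[Si](C)(C)C(C)(C)C)c1)CC2=O | intermediate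
17 | (2E)-4-[(2S)-2-{3,4-bis[(tert-butyldimethylsilyl)oxy]phenyl}-7-[(tert-butyldimethylsilyl)oxy]-5-hydroxy-4-oxo-3,4-dihydro-2H-chromen-8-yl]-2-methylbut-2-en-1-yl acetate | CC(=O)OC/C(C)=C/Cc1c(O[Si](C)(C)C(C)(C)C)cc(O)c2c1O[C@H](c1ccc(O[Si](C)(C)C(C)(C)C)c(O[Si](C)(C)C(C)(C)C)c1)CC2=O | intermediate
18 | Kanzonol S, (2E)-4-[(2S)-2-(3,4-dihydroxyphenyl)-5,7-dihydroxy-4-oxo-3,4-dihydro-2H-chromen-8-yl]-2-methylbut-2-en-1-yl acetate | CC(=O)OC/C(C)=C/Cc1c(O)cc(O)c2c1O[C@H](c1ccc(O)c(O)c1)CC2=O | target

## Step count and risks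

Total step count: 11 steps.
Longest linear sequence: 7 steps (steps 1, 2, 3, 4, 9, 10, 11; 1 → 2 → 3 → 4 → 5 → 14 → 17 → 18).

Steps most likely to fail:

1. Step 10 (key step). The olefin geometry could leak if one of the two shifts passes through a boat transition state. The relay could also stop at the ortho stage if the first dienone enolises before the Cope shift, or the Lewis acid could ionise the allyl ether so that the side chain is lost. Fallback (geometry is set after the relay instead of being carried through it): the fallback sets out from 13 and prenol 1. Mitsunobu etherification (PPh3, DIAD, THF) would give the (2S)-5-prenyloxy flavanone tris-silyl ether F1. The same Eu(fod)3 relay, in which the two equal methyl groups make geometry a non-issue, would give the (2S)-8-prenyl-5-hydroxy flavanone tris-silyl ether F2. Catalytic SeO2 with t-BuOOH in CH2Cl2 would oxidise the methyl group trans to the aryl-CH2 chain to the (E)-allylic alcohol F3. One equivalent of Ac2O in pyridine at 0 °C would acetylate the primary alcohol in preference to the chelated C5 hydroxyl, and the route is rejoined at 17.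

2. Step 8. The rhodium enolate could undergo β-aryloxide elimination (ring opening to the chalcone) with unselective reclosure. Addition to the electron-rich, chelated chromone could also be slow, with competing protodeboronation. Either process erodes enantiomeric purity. Fallback (resolution instead of asymmetric induction): the fallback sets out from 12 and 10. A non-enantioselective conjugate addition with Pd(OCOCF3)2 and 2,2'-bipyridine in aqueous 1,2-dichloroethane would give the racemic flavanone F4. Noyori-type transfer hydrogenation with RuCl(p-cymene)[(R,R)-TsDPEN] and HCO2H/Et3N, stopped near half conversion, is expected to reduce the 2R enantiomer to the cis-(2R,4R)-flavan-4-ol F5. This alcohol is separated, and the unreacted 2S ketone rejoins the route as 13.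

3. Step 9. The hindered, hydrogen-bonded C5 phenol could react slowly, so that the activated alcohol is consumed by SN2′ attack or elimination instead of clean O-alkylation. Fallback (π-allyl chemistry instead of redox condensation): the fallback sets out from 5 and 13. Methyl chloroformate and pyridine would convert 5 into the mixed carbonate (E)-4-[(methoxycarbonyl)oxy]-2-methylbut-2-en-1-yl acetate F6. Pd(PPh3)4 in THF at room temperature should ionise the carbonate in preference to the acetate. The methoxide released would deprotonate 13, and attack of the phenoxide at the unsubstituted terminus of the allyl–palladium complex would give 14, where the route is rejoined.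

## Further compounds

F1 | step 10 | (2S)-2-{3,4-bis[(tert-butyldimethylsilyl)oxy]phenyl}-7-[(tert-butyldimethylsilyl)oxy]-5-[(3-methylbut-2-en-1-yl)oxy]-2,3-dihydro-4H-chromen-4-one | CC(C)=CCOc1cc(O[Si](C)(C)C(C)(C)C)cc2c1C(=O)C[C@@H](c1ccc(O[Si](C)(C)C(C)(C)C)c(O[Si](C)(C)C(C)(C)C)c1)O2
F2 | step 10 | (2S)-2-{3,4-bis[(tert-butyldimethylsilyl)oxy]phenyl}-7-[(tert-butyldimethylsilyl)oxy]-5-hydroxy-8-(3-methylbut-2-en-1-yl)-2,3-dihydro-4H-chromen-4-one | CC(C)=CCc1c(O[Si](C)(C)C(C)(C)C)cc(O)c2c1O[C@H](c1ccc(O[Si](C)(C)C(C)(C)C)c(O[Si](C)(C)C(C)(C)C)c1)CC2=O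
F3 | step 10 | (2S)-2-{3,4-bis[(tert-butyldimethylsilyl)oxy]phenyl}-7-[(tert-butyldimethylsilyl)oxy]-5-hydroxy-8-[(2E)-4-hydroxy-3-methylbut-2-en-1-yl]-2,3-dihydro-4H-chromen-4-one | OC/C(C)=C/Cc1c(O[Si](C)(C)C(C)(C)C)cc(O)c2c1O[C@H](c1ccc(O[Si](C)(C)C(C)(C)C)c(O[Si](C)(C)C(C)(C)C)c1)CC2=O
F4 | step 8 | rac-2-{3,4-bis[(tert-butyldimethylsilyl)oxy]phenyl}-7-[(tert-butyldimethylsilyl)oxy]-5-hydroxy-2,3-dihydro-4H-chromen-4-one | c1c(O[Si](C)(C)C(C)(C)C)cc(O)c2c1OC(c1ccc(O[Si](C)(C)C(C)(C)C)c(O[Si](C)(C)C(C)(C)C)c1)CC2=O
F5 | step 8 | (2R,4R)-2-{3,4-bis[(tert-butyldimethylsilyl)oxy]phenyl}-7-[(tert-butyldimethylsilyl)oxy]-3,4-dihydro-2H-chromene-4,5-diol | c1c(O[Si](C)(C)C(C)(C)C)cc(O)c2c1O[C@@H](c1ccc(O[Si](C)(C)C(C)(C)C)c(O[Si](C)(C)C(C)(C)C)c1)C[C@H]2O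
F6 | step 9 | (E)-4-[(methoxycarbonyl)oxy]-2-methylbut-2-en-1-yl acetate | CC(=O)OC/C(C)=C/COC(=O)OC
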